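**Retrosynthetic overview**
1. The last two bonds are the C5–O isovalerate (acylation) and the C7–OAr ether (Mitsunobu with purchased umbelliferone). They lead back to a cis-(1S,5R) 5-silyloxy-α-cyclogeraniol.
2. C1–H and C7–OH come from hydroboration of an exocyclic/endocyclic diene. The diene is made by Peterson methylenation of (5R)-5-silyloxy-2,6,6-trimethylcyclohex-2-enone, so C5 relays its configuration to C1.
3. The cyclohexene is the only ring that has to be built. It is closed at C2=C3 by ring-closing metathesis of an acyclic 1,7-dienol, made from isopropenyl Grignard and an α,α-dimethyl aldehyde.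
4. The key C–C bond is C4–C5. A Brown asymmetric carbonyl allylation joins methyl 2,2-dimethyl-3-oxopropanoate (C5–C6–C1 piece) with an allylborane (C3–C4 piece) and sets the (5R) centre.
5. Ring order: the coumarin bicycle is bought, the carbocycle is formed in step 7, and the two are joined in step 12.

Reading and locants: C1 = CH–CH2OAr, C2 = C(Me)=, C3 = =CH, C4 = CH2, C5 = CH–O, C6 = CMe2, C7 = exocyclic CH2O. The SMILES is read as (1S,5R), which places CH2OAr and O-acyl cis. Compound 3 is assumed bought as its pentane solution.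

Step 1
Reactants: 1 methyl 3-hydroxy-2,2-dimethylpropanoate
Product: 2 methyl 2,2-dimethyl-3-oxopropanoate
Conditions: TEMPO (10 mol %), PhI(OAc)2 (1.1 equiv), CH2Cl2, rt; distil
Reagents that add atoms: none
Why: The oxoammonium-mediated (TEMPO) alcohol oxidation stops at the aldehyde in anhydrous medium, and 2 has no α-hydrogen, so it can neither enolise nor self-condense.

Step 2
Reactants: 2 methyl 2,2-dimethyl-3-oxopropanoate; 3 B-allylbis(isopinocampheyl)borane derived from (−)-α-pinene
Product: 5 methyl (3R)-3-hydroxy-2,2-dimethylhex-5-enoate, via borinate ester 4 (not isolated)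
Conditions: 3 (1.2 equiv, 1 M in pentane), Et2O, −78 °C, 3 h; then 3 M aq NaOH, 30% H2O2, 0 °C to rt
Reagents that add atoms: none
Why: In this Brown asymmetric allylboration (carbonyl allylation through a closed chair transition state) the isopinocampheyl groups from (−)-α-pinene send the allyl group to the Re face of the α-quaternary aldehyde, which forms C4–C5 and sets (R) at C5 (typically 90–96% ee, checked on the Mosher ester) while the hindered ester survives the short oxidative work-up.

Step 3
Reactants: 5 methyl (3R)-3-hydroxy-2,2-dimethylhex-5-enoate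
Product: 6 methyl (3R)-3-{[tert-butyl(dimethyl)silyl]oxy}-2,2-dimethylhex-5-enoate
Conditions: TBSOTf (1.3 equiv), 2,6-lutidine (2 equiv), CH2Cl2, 0 °C to rt
Reagents that add atoms: tert-butyldimethylsilyl triflate, CC(C)(C)[Si](C)(C)OS(=O)(=O)C(F)(F)F
Why: Silyl ether formation needs the reactive silyl triflate because the carbinol is neopentylic, and the TBS group then survives hydride, Grignard, organolithium, KH, borane and Mitsunobu conditions without touching C5.

Step 4
Reactants: 6 methyl (3R)-3-{[tert-butyl(dimethyl)silyl]oxy}-2,2-dimethylhex-5-enoate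
Product: 7 (3R)-3-{[tert-butyl(dimethyl)silyl]oxy}-2,2-dimethylhex-5-en-1-ol
Conditions: DIBAL-H (2.5 equiv), CH2Cl2, −78 to 0 °C; aq potassium sodium tartrate
Reagents that add atoms: none
Why: Ester reduction with excess DIBAL-H runs through to the neopentyl primary alcohol, which is more dependable than stopping a hindered ester at the aldehyde, and neither the silyl ether nor the terminal alkene reacts at or below 0 °C.

Step 5
Reactants: 7 (3R)-3-{[tert-butyl(dimethyl)silyl]oxy}-2,2-dimethylhex-5-en-1-ol
Product: 8 (3R)-3-{[tert-butyl(dimethyl)silyl]oxy}-2,2-dimethylhex-5-enal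
Conditions: Dess–Martin periodinane (1.2 equiv), CH2Cl2, rt
Reagents that add atoms: none
Why: Dess–Martin oxidation gives the non-enolisable α-quaternary aldehyde under near-neutral conditions, so there is no β-elimination or silyl loss.

Step 6
Reactants: 8 (3R)-3-{[tert-butyl(dimethyl)silyl]oxy}-2,2-dimethylhex-5-enal; 9 isopropenylmagnesium bromide
Product: 10 (5R)-5-{[tert-butyl(dimethyl)silyl]oxy}-2,4,4-trimethylocta-1,7-dien-3-ol (C3 epimer mixture)
Conditions: 9 (1.5 equiv, 0.5 M in THF), THF, −78 to 0 °C; sat. aq NH4Cl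
Reagents that add atoms: none
Why: Grignard 1,2-addition to an aldehyde that cannot enolise installs C2 and its methyl group, and the new carbinol centre, formed as an epimer mixture, needs no control because step 8 turns it into a ketone.

Step 7
Reactants: 10 (5R)-5-{[tert-butyl(dimethyl)silyl]oxy}-2,4,4-trimethylocta-1,7-dien-3-ol
Product: 11 (5R)-5-{[tert-butyl(dimethyl)silyl]oxy}-2,6,6-trimethylcyclohex-2-en-1-ol (C1 epimer mixture)
Conditions: second-generation Grubbs catalyst RuCl2(=CHPh)(PCy3)(H2IMes) (3 mol %), CH2Cl2 (0.01 M), 40 °C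
Reagents that add atoms: none
Why: Ring-closing metathesis of a monosubstituted and a 1,1-disubstituted alkene closes the six-membered ring at C2=C3 with loss of ethene, helped by the gem-dimethyl (Thorpe–Ingold) effect and by the tolerance of the ruthenium carbene for free allylic alcohols.

Step 8
Reactants: 11 (5R)-5-{[tert-butyl(dimethyl)silyl]oxy}-2,6,6-trimethylcyclohex-2-en-1-ol
Product: 12 (5R)-5-{[tert-butyl(dimethyl)silyl]oxy}-2,6,6-trimethylcyclohex-2-en-1-one
Conditions: Dess–Martin periodinane (1.3 equiv), CH2Cl2, rt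
Reagents that add atoms: none
Why: Dess–Martin oxidation of the hindered allylic alcohol merges both epimers into one enone whose carbonyl carbon is C1 and which has no α-hydrogen.

Step 9
Reactants: 12 (5R)-5-{[tert-butyl(dimethyl)silyl]oxy}-2,6,6-trimethylcyclohex-2-en-1-one; 13 (trimethylsilyl)methyllithium
Product: 14 (5R)-5-{[tert-butyl(dimethyl)silyl]oxy}-2,6,6-trimethyl-1-[(trimethylsilyl)methyl]cyclohex-2-en-1-ol
Conditions: 13 (2 equiv, 1 M in pentane), THF, −78 to 0 °C; sat. aq NH4Cl
Reagents that add atoms: none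
Why: In this first half of a Peterson olefination the hard α-silyl organolithium adds 1,2 to the non-enolisable enone, as other organolithiums do with 2,6,6-trimethylcyclohex-2-enone, and the configuration of the new tertiary carbinol is irrelevant because it is lost in step 10.

Step 10
Reactants: 14 (5R)-5-{[tert-butyl(dimethyl)silyl]oxy}-2,6,6-trimethyl-1-[(trimethylsilyl)methyl]cyclohex-2-en-1-ol
Product: 15 tert-butyl(dimethyl){[(1R)-4,6,6-trimethyl-5-methylidenecyclohex-3-en-1-yl]oxy}silane
Conditions: KH (2 equiv), THF, 0 °C to rt; H2O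
Reagents that add atoms: none
Why: Base-induced Peterson syn-elimination of the potassium β-silyl alkoxide is regiospecific, so the new double bond can only be the exocyclic C1=C7 methylene and no allyl cation that could scramble the diene is formed.

Step 11
Reactants: 15 tert-butyl(dimethyl){[(1R)-4,6,6-trimethyl-5-methylidenecyclohex-3-en-1-yl]oxy}silane
Product: 17 [(1S,5R)-5-{[tert-butyl(dimethyl)silyl]oxy}-2,6,6-trimethylcyclohex-2-en-1-yl]methanol, via B-alkyl-9-BBN adduct 16 (not isolated)
Conditions: 9-BBN-H (1.3 equiv, 0.5 M in THF), THF, 0 °C to rt; then 3 M aq NaOH, 30% H2O2, 0 °C to rt; chromatography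
Reagents that add atoms: 9-borabicyclo[3.3.1]nonane, [H]B1C2CCCC1CCC2 (boron in 16 only); hydrogen peroxide, OO
Why: In the hydroboration–oxidation 9-BBN puts boron on the open exocyclic CH2 and delivers H to C1 from the face opposite the pseudoaxial C6 methyl (the same axial trajectory by which hydride reduces 2,2-dimethylcyclohexanones), so CH2OH ends up equatorial and cis to the equatorial C5 silyl ether, which is (1S), while the trisubstituted ring alkene is far too slow to react.

Step 12
Reactants: 17 [(1S,5R)-5-{[tert-butyl(dimethyl)silyl]oxy}-2,6,6-trimethylcyclohex-2-en-1-yl]methanol; 18 umbelliferone (7-hydroxy-2H-chromen-2-one)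
Product: 19 7-{[(1S,5R)-5-{[tert-butyl(dimethyl)silyl]oxy}-2,6,6-trimethylcyclohex-2-en-1-yl]methoxy}-2H-chromen-2-one
Conditions: 18 (1.3 equiv), PPh3 (1.5 equiv), DIAD (1.5 equiv), THF, 0 °C to rt
Reagents that add atoms: none
Why: In the Mitsunobu etherification the acidic phenol (pKa about 8) displaces the oxyphosphonium of the primary alcohol in an SN2 step at C7, which is not a stereocentre, so C1 and C5 are untouched and the lactone sees no strong base.

Step 13
Reactants: 19 7-{[(1S,5R)-5-{[tert-butyl(dimethyl)silyl]oxy}-2,6,6-trimethylcyclohex-2-en-1-yl]methoxy}-2H-chromen-2-one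
Product: 20 7-{[(1S,5R)-5-hydroxy-2,6,6-trimethylcyclohex-2-en-1-yl]methoxy}-2H-chromen-2-one
Conditions: 48% aq HF, MeCN, 0 °C to rt (plastic vessel)
Reagents that add atoms: none
Why: Fluoride-driven desilylation frees the hindered C5 alcohol with retention because only the O–Si bond breaks, while the aryl ether, the coumarin lactone and the trisubstituted alkene are inert to this weak acid.

Step 14
Reactants: 20 7-{[(1S,5R)-5-hydroxy-2,6,6-trimethylcyclohex-2-en-1-yl]methoxy}-2H-chromen-2-one; 21 3-methylbutanoyl chloride (isovaleryl chloride)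
Product: 22 (1R,5S)-4,6,6-trimethyl-5-{[(2-oxo-2H-chromen-7-yl)oxy]methyl}cyclohex-3-en-1-yl 3-methylbutanoate (target; (1S,5R) in the locants used above)
Conditions: 21 (1.5 equiv), Et3N (2 equiv), DMAP (0.2 equiv), CH2Cl2, 0 °C to rt
Reagents that add atoms: none
Why: DMAP-catalysed acylation (nucleophilic acyl-transfer catalysis) esterifies the equatorial neopentylic alcohol at oxygen, so C5 keeps its configuration and the target results.

**Compound list**
1 | methyl 3-hydroxy-2,2-dimethylpropanoate | COC(=O)C(C)(C)CO | starting material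
2 | methyl 2,2-dimethyl-3-oxopropanoate | COC(=O)C(C)(C)C=O | intermediate
3 | B-allylbis(isopinocampheyl)borane derived from (−)-α-pinene | C=CCB([C@H]1C[C@H]2C[C@@H]([C@@H]1C)C2(C)C)[C@H]1C[C@H]2C[C@@H]([C@@H]1C)C2(C)C | starting material
4 | methyl (3R)-3-{[bis(isopinocampheyl)boranyl]oxy}-2,2-dimethylhex-5-enoate | C=CC[C@@H](OB([C@H]1C[C@H]2C[C@@H]([C@@H]1C)C2(C)C)[C@H]1C[C@H]2C[C@@H]([C@@H]1C)C2(C)C)C(C)(C)C(=O)OC | intermediate
5 | methyl (3R)-3-hydroxy-2,2-dimethylhex-5-enoate | C=CC[C@@H](O)C(C)(C)C(=O)OC | intermediate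
6 | methyl (3R)-3-{[tert-butyl(dimethyl)silyl]oxy}-2,2-dimethylhex-5-enoate | C=CC[C@@H](O[Si](C)(C)C(C)(C)C)C(C)(C)C(=O)OC | intermediate
7 | (3R)-3-{[tert-butyl(dimethyl)silyl]oxy}-2,2-dimethylhex-5-en-1-ol | C=CC[C@@H](O[Si](C)(C)C(C)(C)C)C(C)(C)CO | intermediate
8 | (3R)-3-{[tert-butyl(dimethyl)silyl]oxy}-2,2-dimethylhex-5-enal | C=CC[C@@H](O[Si](C)(C)C(C)(C)C)C(C)(C)C=O | intermediate
9 | isopropenylmagnesium bromide | CC(=C)[Mg]Br | starting material
10 | (5R)-5-{[tert-butyl(dimethyl)silyl]oxy}-2,4,4-trimethylocta-1,7-dien-3-ol (C3 epimers) | C=CC[C@@H](O[Si](C)(C)C(C)(C)C)C(C)(C)C(O)C(C)=C | intermediate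
11 | (5R)-5-{[tert-butyl(dimethyl)silyl]oxy}-2,6,6-trimethylcyclohex-2-en-1-ol (C1 epimers) | CC1=CC[C@@H](O[Si](C)(C)C(C)(C)C)C(C)(C)C1O | intermediate
12 | (5R)-5-{[tert-butyl(dimethyl)silyl]oxy}-2,6,6-trimethylcyclohex-2-en-1-one | CC1=CC[C@@H](O[Si](C)(C)C(C)(C)C)C(C)(C)C1=O | intermediate
13 | (trimethylsilyl)methyllithium | [Li]C[Si](C)(C)C | starting material
14 | (5R)-5-{[tert-butyl(dimethyl)silyl]oxy}-2,6,6-trimethyl-1-[(trimethylsilyl)methyl]cyclohex-2-en-1-ol | CC1=CC[C@@H](O[Si](C)(C)C(C)(C)C)C(C)(C)C1(O)C[Si](C)(C)C | intermediate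
15 | tert-butyl(dimethyl){[(1R)-4,6,6-trimethyl-5-methylidenecyclohex-3-en-1-yl]oxy}silane | CC1=CC[C@@H](O[Si](C)(C)C(C)(C)C)C(C)(C)C1=C | intermediate
16 | 9-{[(1S,5R)-5-{[tert-butyl(dimethyl)silyl]oxy}-2,6,6-trimethylcyclohex-2-en-1-yl]methyl}-9-borabicyclo[3.3.1]nonane | CC1=CC[C@@H](O[Si](C)(C)C(C)(C)C)C(C)(C)[C@H]1CB1C2CCCC1CCC2 | intermediate
17 | [(1S,5R)-5-{[tert-butyl(dimethyl)silyl]oxy}-2,6,6-trimethylcyclohex-2-en-1-yl]methanol | CC1=CC[C@@H](O[Si](C)(C)C(C)(C)C)C(C)(C)[C@H]1CO | intermediate
18 | umbelliferone (7-hydroxy-2H-chromen-2-one) | Oc1ccc2ccc(=O)oc2c1 | starting material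
19 | 7-{[(1S,5R)-5-{[tert-butyl(dimethyl)silyl]oxy}-2,6,6-trimethylcyclohex-2-en-1-yl]methoxy}-2H-chromen-2-one | CC1=CC[C@@H](O[Si](C)(C)C(C)(C)C)C(C)(C)[C@H]1COc1ccc2ccc(=O)oc2c1 | intermediate
20 | 7-{[(1S,5R)-5-hydroxy-2,6,6-trimethylcyclohex-2-en-1-yl]methoxy}-2H-chromen-2-one | CC1=CC[C@@H](O)C(C)(C)[C@H]1COc1ccc2ccc(=O)oc2c1 | intermediate
21 | 3-methylbutanoyl chloride | CC(C)CC(=O)Cl | starting material
22 | (1R,5S)-4,6,6-trimethyl-5-{[(2-oxo-2H-chromen-7-yl)oxy]methyl}cyclohex-3-en-1-yl 3-methylbutanoate | CC1=CC[C@@H](OC(=O)CC(C)C)C(C)(C)[C@H]1COc1ccc2ccc(=O)oc2c1 | target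

**Total step count:** 14. **Longest linear sequence:** 14 steps (1 to 22).

**Steps most likely to fail and their fallbacks**

**Step 11** is the most exposed, because the C1 centre rests on the facial preference of 9-BBN for diene 15, which is argued here by analogy, not proven.
- The fallback sets out from 12 and comes back at 17.
- Corey–Chaykovsky epoxidation with dimethylsulfonium methylide (Me3SI, n-BuLi, THF, 0 °C) adds CH2 1,2 to the enone. It gives the vinyl oxirane (3S,7R)-7-{[tert-butyl(dimethyl)silyl]oxy}-4,8,8-trimethyl-1-oxaspiro[2.5]oct-4-ene F2, with the oxygen on the face of the silyl ether.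
- Formate hydrogenolysis under zerovalent palladium catalysis follows (Pd2(dba)3·CHCl3, n-Bu3P, HCO2H, Et3N, THF, rt). It replaces the allylic C1–O bond by C1–H with inversion and leaves C2=C3 where it is.
- C1 is then fixed by a stereospecific substitution on an isolable, separable epoxide, and the product is 17.

**Step 9** comes next, because the carbonyl of 12 is flanked by a quaternary carbon and a methyl-bearing sp2 carbon and may resist the silylmethyl nucleophile.
- The fallback sets out from 12 and comes back at 15.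
- MeLi, the smallest carbon nucleophile (Et2O, −78 °C), gives (5R)-5-{[tert-butyl(dimethyl)silyl]oxy}-1,2,6,6-tetramethylcyclohex-2-en-1-ol F1.
- F1 is dehydrated with the Burgess reagent (toluene, 50 °C).
- C6 is quaternary and C2 is sp2, so the syn-elimination can only take a hydrogen from the new methyl group, and it delivers 15.

**Step 12** is third, because the SN2 displacement at C7 takes place next to a carbon crowded by C6Me2 and the C2 methyl.
- The fallback sets out from 17 and comes back at 19 by forming the other C–O bond.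
- Alcohol 17 is coupled through its oxygen with purchased 7-bromocoumarin (O=c1ccc2ccc(Br)cc2o1) in a palladium-catalysed C–O cross-coupling ([Pd(allyl)Cl]2, RockPhos, Cs2CO3, toluene, 90 °C).
- No substitution at C7 is needed. New compounds made on this path: none F0.

**Further compounds**
F1 | step 9 | (5R)-5-{[tert-butyl(dimethyl)silyl]oxy}-1,2,6,6-tetramethylcyclohex-2-en-1-ol | CC1=CC[C@@H](O[Si](C)(C)C(C)(C)C)C(C)(C)C1(C)O
F2 | step 11 | (3S,7R)-7-{[tert-butyl(dimethyl)silyl]oxy}-4,8,8-trimethyl-1-oxaspiro[2.5]oct-4-ene | CC1=CC[C@@H](O[Si](C)(C)C(C)(C)C)C(C)(C)[C@]12CO2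
F0 | step 12 | none | none
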